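At 0.200 h Thursday's flask already reads target at 82.1 % of target plus isomer of the product, and we bracket that share.

| flask | starting material | protic impurity | remark | time |
|---|---|---|---|---|
| Thursday's | 0.050 M | 0.050 M | the very flask that is asked about, followed so far |  |
| Wednesday's | 0.10 M | 0.050 M | run made earlier |  |
| flask | 0.050 M | 0.0500 M |  | 12 h |

- Thursday's (time / h: target / %, isomer of the product / %): 0.200: 4.6, 1.0; 0.333: 5.3, 3.1; 0.500: 8.3, 3.7; 0.833: 11.0, 9.4; 1.33: 13.9, 17.4; 2.50: 12.8, 30.4
- Wednesday's (time / h: target / %, isomer of the product / %): 0.500: 7.2, 4.9; 1.50: 13.5, 19.1; 3.00: 14.0, 35.6; 5.00: 9.5, 45.1; 6.00: 7.8, 48.4; 8.00: 4.7, 48.9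

(scatter of a reading: 0.5 percentage points)

- share of target in target plus isomer of the product at 3.0 min
- share of target in target plus isomer of the product at 40 min
- share of target in target plus isomer of the product at 12 h



Within scatter the share falls with time in both runs, so we take a later reading as a floor and an earlier one as a ceiling. At 3.0 min the ceiling is 100 % and the floor is 82.1 %, a soft floor resting on a total of 5.60 % read with a scatter of 0.5 percentage points. At 40 min Thursday's flask gives a ceiling of 69.2 % and a floor of 53.9 %.

For 12 h we borrow Wednesday's run, which carries half the impurity per starting material. Its share of 41.4 % at 1.50 h still lies between Thursday's 44.4 % at 1.33 h and 29.6 % at 2.50 h. Wednesday's 8.77 % at 8.00 h is therefore our ceiling. The two-hour retention, Wednesday's share at 8.00 h over its share at 6.00 h, reads 63.2 %. Applying it over the remaining 4.00 h gives a floor of 3.50 %, on the supposition that the share falls no faster than between those two readings.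

The forecast gives 80 %, 58 % and 4 %, calling its late figure “the least certain”; its first number stands below our floor.

The flask gives 94.4 %, 58.5 % and 4.21 %, each above its floor and below its ceiling.

    starting material ⇌ other conformer (K = 9.50, k = 2.00 × 10⁻⁴ s⁻¹)
    starting material ⇌ target (K = 2.80, k = 5.70 × 10⁻⁵ s⁻¹)
    other conformer → isomer of the product (k = 1.90 × 10⁻⁴ s⁻¹)
    other conformer ⇌ third conformer (K = 0.900, k = 1.20 × 10⁻⁴ s⁻¹)
    third conformer → third product (k = 1.10 × 10⁻⁴ s⁻¹)
    target → over-reaction product (k = 4.70 × 10⁻⁵ s⁻¹)
    other conformer + protic impurity → quenched substrate (k = 0.00140 M⁻¹ s⁻¹)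

The neighbouring flask, charged with 0.085 M of protic impurity, gets the same reckoning: ceiling 8.77 %, retention 63.2 %, floor 3.50 % at 12 h. Its share there is 4.72 %, above that floor and below that ceiling. At 40 min the neighbouring flask gives 59.3 %, inside the bracket from 53.9 % to 69.2 %. At 12 h the neighbouring flask keeps 85 % of its protic impurity and holds isomer of the product at 43.8 %, against 50.2 % in the flask.

The data were generated by integration for an exercise; scatter was added.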